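All constants are assumed; the rest is arithmetic.

Set this flask beside a neighbour charged with 0.24 M of substrate, and ask how much gas each solution keeps.

substrate 0.40 M; gas phase 13 mM (held); time 20 s

    gas phase ⇌ dissolved gas, rate k1*(csat - [dissolved gas]) (k1 = 19 /s, csat = 13 mM)
    dissolved gas + target → over-reacted product (k2 = 1.4 /M/s)
    crystals ⇌ target, rate k3*(cs3 - [target]) while solid is left; crystals form when [target] > cs3 (cs3 = 0.37 M, k3 = 1.1 /s)
    substrate + dissolved gas ⇌ target (K4 = 140 /M, k4 = 8.6 /M/s)
    substrate ⇌ dormant form (K5 = 2.5, k5 = 0.95 /s)

- amount of target and crystals together at 20 s, in percent of the substrate charged
- concentration of dissolved gas in solution at 2.0 s, in percent of saturation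
- the change that raises the amount of target and crystals together at 20 s, in percent of the substrate charged most ("none" if none brings more than 2 percentage points) (Saturday's / Thursday's / Wednesday's / Tuesday's / none)
- amount of target and crystals together at 20 s, in percent of the substrate charged, after Tuesday's

- amounts and yields of target count crystals too
- given per volume of solution although it is solid: crystals
- at the start none of the gas is dissolved
- run time (flask): 20 s

- Saturday's: doubling the transfer coefficient of step 1, all else as stated
- Thursday's: doubling the dissolution coefficient of step 3, all else as stated
- Wednesday's: doubling the saturation concentration of gas phase, all else as stated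
- Tuesday's: doubling the solubility in step 3, all else as stated

Write the balance of dissolved gas. The gas phase is held, and step 1 could deliver 1235% of the charge by 20 s into a solution kept empty, more than the charge itself, so take substrate as the limiting reagent. Two rates stand in it. Transfer refills the gap to saturation at 19 /s, and addition to substrate consumes the gas at a rate set by free substrate. Take that substrate from the dormant equilibrium, because the forward half-life of 0.73 s is shorter than the earlier time: it is 0.114 M. Counting addition forward, demand is 0.983 /s.

Call transfer coefficient over demand the gas hold 19.3. Set the balance to zero: the solution stands at hold over one plus hold, 95.1% of saturation.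

So addition is pseudo-first-order in substrate. Its equilibrium at full saturation, dormant form counted, caps target at 0.137 M, and over-reaction can only lower that. Target therefore stays under 34.2% of the charge, and crystals do not form in this flask because the cap lies below the solubility. Tuesday's and Thursday's then add nothing. Score each change by the gas it adds, as a fraction of present saturation: Wednesday's wins. This reckoning stops at a bound for the yield.

The forecast commits to values: 24%, 95.3%, Wednesday's, and 24% after Tuesday's, holding that “only doubling the saturation concentration clearly raises the yield”.

This flask gives 24.3%, 95.5%, Wednesday's and 24.3%. Wednesday's gains 7.7 percentage points against 0.21 points for Saturday's, with crystals at 0% in this flask at 20.0 s. Now use the gas hold on the neighbour: its charge raises the hold to 32.2, which puts dissolved gas at 0.0126 M, and the neighbour reads 0.0129 M at 20.0 s.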